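**Retrosynthetic overview**
- Last step: C6–OOH and the C7=C8 isopropenyl end come from a Schenck ene reaction of singlet oxygen on the prenyl terminus of a (4S)-4-hydroxygeranyl aryl ether.
- Aryl ether C1–O: Mitsunobu coupling of a bought 4-hydroxycoumarin with the primary hydroxyl of a (2E,4S)-octa-2,6-diene-1,4-diol.
- Key bond C3–C4: a (+)-sparteine-lithiated homoprenyl carbamate (C4 as a chiral α-oxy carbanion, a carbinol carbon with reversed polarity) is joined to the boron-bearing alkenyl carbon C3 of a (Z)-alkenyl boronate. Boronate formation, 1,2-metallate shift and C–B oxidation give the 4S carbinol and the 2E alkene in one flask.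
- Fragments: the carbamate from 4-methylpent-3-en-1-ol; the alkenyl boronate from but-2-yn-1-ol by silylation and Cu-catalysed syn-protoboration.
- Rings: none is built; the coumarin bicycle is bought intact and attached late.

Assumption: 4-hydroxy-5-methylcoumarin and (+)-sparteine are bought as catalogue chemicals.

**Step 1**
Reactants: 1 but-2-yn-1-ol
Product: 2 (but-2-yn-1-yloxy)triethylsilane
Conditions: TESCl (1.1 equiv), imidazole (1.5 equiv), CH2Cl2, 0 °C to rt
Reagents that add atoms: chlorotriethylsilane CC[Si](Cl)(CC)CC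
Why: Standard O-silylation (silyl ether protection); C1 must carry a poor leaving group in step 4, because an aryloxy group there would be expelled in an SN2′-type 1,2-shift of the boronate complex, which is why the coumarin is attached only afterwards.

**Step 2**
Reactants: 2 (but-2-yn-1-yloxy)triethylsilane
Product: 3 triethyl{[(2Z)-3-(4,4,5,5-tetramethyl-1,3,2-dioxaborolan-2-yl)but-2-en-1-yl]oxy}silane
Conditions: B2pin2 (1.1 equiv), CuCl (5 mol%), PCy3 (6 mol%), NaOtBu (10 mol%), MeOH (2 equiv), THF, rt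
Reagents that add atoms: bis(pinacolato)diboron CC1(C)OB(OC1(C)C)B1OC(C)(C)C(C)(C)O1
Why: Copper-catalysed protoboration (formal hydroboration) of a propargylic ether: syn-borylcupration puts boron on the alkyne carbon remote from the inductively withdrawing CH2OSi group and MeOH protonates the C–Cu bond with retention, so boron ends trans to CH2O (the future 2E geometry).

**Step 3**
Reactants: 4 4-methylpent-3-en-1-ol
Product: 5 4-methylpent-3-en-1-yl N,N-di(propan-2-yl)carbamate
Conditions: iPr2NC(O)Cl (1.2 equiv), Et3N (1.5 equiv), CH2Cl2, reflux, 24 h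
Reagents that add atoms: N,N-diisopropylcarbamoyl chloride CC(C)N(C(C)C)C(Cl)=O
Why: O-Carbamoylation of a primary alcohol; the hindered carbamate directs and stabilises the α-lithiation in step 4 and later serves as the leaving group.

**Step 4**
Reactants: 5 4-methylpent-3-en-1-yl N,N-di(propan-2-yl)carbamate; 3 triethyl{[(2Z)-3-(4,4,5,5-tetramethyl-1,3,2-dioxaborolan-2-yl)but-2-en-1-yl]oxy}silane
Product: 10 (2E,4S)-3,7-dimethylocta-2,6-diene-1,4-diol, via lithiated carbamate 6 (not isolated), via boronate complex 7 (not isolated), via allylic boronic ester 8 (not isolated), via silyl ether alcohol 9 (not isolated)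
Conditions: 5 (1.3 equiv), (+)-sparteine (1.3 equiv), s-BuLi (1.25 equiv), Et2O, −78 °C, 5 h; 3 (1.0 equiv), −78 °C, 1 h; MgBr2·OEt2, −78 °C to reflux, 16 h; 2 M NaOH/30% H2O2, THF, 0 °C to rt; Na2S2O3, then 1 M HCl, MeOH, 0 °C, 30 min
Reagents that add atoms: hydrogen peroxide OO
Why: Hoppe–Aggarwal lithiation–borylation: s-BuLi/(+)-sparteine removes the pro-R α-proton of 5 to give the configurationally stable (R)-α-oxy carbanion 6, which adds to boron of 3 with retention (7); MgBr2-assisted anti 1,2-metallate (Matteson-type) shift of the alkenyl group expels the carbamate with inversion to give (S)-allylboronate 8 with the alkene geometry intact, and stereoretentive B→OH oxidation (9) followed by acid desilylation gives the 4S diol (expected er about 95:5 or better).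

**Step 5**
Reactants: 10 (2E,4S)-3,7-dimethylocta-2,6-diene-1,4-diol; 11 4-hydroxy-5-methyl-2H-chromen-2-one
Product: 12 4-{[(2E,4S)-4-hydroxy-3,7-dimethylocta-2,6-dien-1-yl]oxy}-5-methyl-2H-chromen-2-one
Conditions: PPh3 (1.1 equiv), DIAD (1.1 equiv), THF, 0 °C to rt
Reagents that add atoms: none
Why: Mitsunobu etherification: the acidic 4-hydroxycoumarin (pKa about 4) displaces the activated primary allylic hydroxyl by SN2, the hindered secondary C4 hydroxyl is left alone with limiting reagents, and no stereocentre is touched.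

**Step 6**
Reactants: 12 4-{[(2E,4S)-4-hydroxy-3,7-dimethylocta-2,6-dien-1-yl]oxy}-5-methyl-2H-chromen-2-one
Product: 13 4-{[(2E,4S,6S)-6-hydroperoxy-4-hydroxy-3,7-dimethylocta-2,7-dien-1-yl]oxy}-5-methyl-2H-chromen-2-one
Conditions: O2, TPP (1 mol%), visible light, CH2Cl2, 0 °C, to about 85% conversion; SiO2 chromatography, then normal-phase HPLC
Reagents that add atoms: dioxygen O=O
Why: Schenck ene reaction: sensitised singlet oxygen attacks the electron-rich C6=C7 alkene (C2=C3 is deactivated by two allylic oxygens) and abstracts a C8 methyl hydrogen, giving C6–OOH and the C7=C8 isopropenyl group; the remote C4 carbinol gives essentially no facial bias, so C6 is not set selectively and the 6S target is separated from its 6R epimer (about 1:1) and from the tertiary C7-hydroperoxide regioisomer.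

**Compound list**
1 | but-2-yn-1-ol | CC#CCO | starting material
2 | (but-2-yn-1-yloxy)triethylsilane | CC#CCO[Si](CC)(CC)CC | intermediate
3 | triethyl{[(2Z)-3-(4,4,5,5-tetramethyl-1,3,2-dioxaborolan-2-yl)but-2-en-1-yl]oxy}silane | CC[Si](CC)(CC)OC/C=C(\C)B1OC(C)(C)C(C)(C)O1 | intermediate
4 | 4-methylpent-3-en-1-ol | CC(C)=CCCO | starting material
5 | 4-methylpent-3-en-1-yl N,N-di(propan-2-yl)carbamate | CC(C)=CCCOC(=O)N(C(C)C)C(C)C | intermediate
6 | [(1R)-1-{[di(propan-2-yl)carbamoyl]oxy}-4-methylpent-3-en-1-yl]lithium, as its (+)-sparteine complex (diamine not drawn) | [Li][C@H](CC=C(C)C)OC(=O)N(C(C)C)C(C)C | intermediate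
7 | lithium [(1R)-1-{[di(propan-2-yl)carbamoyl]oxy}-4-methylpent-3-en-1-yl]{(2Z)-4-[(triethylsilyl)oxy]but-2-en-2-yl}(pinacolato)borate | [Li+].CC[Si](CC)(CC)OC/C=C(\C)[B-]1([C@H](CC=C(C)C)OC(=O)N(C(C)C)C(C)C)OC(C)(C)C(C)(C)O1 | intermediate
8 | triethyl{[(2E,4S)-3,7-dimethyl-4-(4,4,5,5-tetramethyl-1,3,2-dioxaborolan-2-yl)octa-2,6-dien-1-yl]oxy}silane | CC[Si](CC)(CC)OC/C=C(\C)[C@@H](B1OC(C)(C)C(C)(C)O1)CC=C(C)C | intermediate
9 | (2E,4S)-3,7-dimethyl-1-[(triethylsilyl)oxy]octa-2,6-dien-4-ol | CC[Si](CC)(CC)OC/C=C(\C)[C@@H](O)CC=C(C)C | intermediate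
10 | (2E,4S)-3,7-dimethylocta-2,6-diene-1,4-diol | OC/C=C(\C)[C@@H](O)CC=C(C)C | intermediate
11 | 4-hydroxy-5-methyl-2H-chromen-2-one | Cc1cccc2oc(=O)cc(O)c12 | starting material
12 | 4-{[(2E,4S)-4-hydroxy-3,7-dimethylocta-2,6-dien-1-yl]oxy}-5-methyl-2H-chromen-2-one | Cc1cccc2oc(=O)cc(OC/C=C(\C)[C@@H](O)CC=C(C)C)c12 | intermediate
13 | 4-{[(2E,4S,6S)-6-hydroperoxy-4-hydroxy-3,7-dimethylocta-2,7-dien-1-yl]oxy}-5-methyl-2H-chromen-2-one | C=C(C)[C@H](C[C@H](O)/C(C)=C/COc1cc(=O)oc2cccc(C)c12)OO | target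

**Totals**
Total step count: 6. Longest linear sequence: 5 (steps 1, 2, 4, 5, 6).

**Steps most likely to fail**

Step 6 (ene reaction). The step will run, but it gives no control at C6 and splits between the secondary and tertiary hydroperoxides, so at best about a quarter of the material is the target. The fallback sets C6 by reagent control; it sets out from 12 and comes back at 13. The C4 hydroxyl is silylated (TBSOTf, 2,6-lutidine, CH2Cl2, −78 °C) to give 4-{[(2E,4S)-4-[(tert-butyldimethylsilyl)oxy]-3,7-dimethylocta-2,6-dien-1-yl]oxy}-5-methyl-2H-chromen-2-one F4. Shi epoxidation of the electron-rich C6=C7 alkene (D-fructose-derived ketone, Oxone, K2CO3 buffer, MeCN–DMM–H2O, 0 °C) gives 4-{[(2E,4S)-4-[(tert-butyldimethylsilyl)oxy]-5-[(2R)-3,3-dimethyloxiran-2-yl]-3-methylpent-2-en-1-yl]oxy}-5-methyl-2H-chromen-2-one F5. Noyori-type isomerisation of the epoxide (TMSOTf, DBU, toluene, −78 °C to rt) opens the tertiary C–O bond without touching C6 and gives 4-{[(2E,4S,6R)-4-[(tert-butyldimethylsilyl)oxy]-3,7-dimethyl-6-[(trimethylsilyl)oxy]octa-2,7-dien-1-yl]oxy}-5-methyl-2H-chromen-2-one F6. The TMS group alone is removed (citric acid, MeOH, 0 °C) to give 4-{[(2E,4S,6R)-4-[(tert-butyldimethylsilyl)oxy]-6-hydroxy-3,7-dimethylocta-2,7-dien-1-yl]oxy}-5-methyl-2H-chromen-2-one F7. Mesylation (MsCl, Et3N, CH2Cl2, −30 °C) gives 4-{[(2E,4S,6R)-4-[(tert-butyldimethylsilyl)oxy]-6-(methanesulfonyloxy)-3,7-dimethylocta-2,7-dien-1-yl]oxy}-5-methyl-2H-chromen-2-one F8. Displacement with inversion by hydroperoxide (50% H2O2, CsOH·H2O, DMF–THF, 0 °C) gives 4-{[(2E,4S,6S)-4-[(tert-butyldimethylsilyl)oxy]-6-hydroperoxy-3,7-dimethylocta-2,7-dien-1-yl]oxy}-5-methyl-2H-chromen-2-one F9, and HF·pyridine (THF, 0 °C) then gives 13. The displacement on an allylic mesylate is itself uncertain (SN2′, elimination, attack on the coumarin), which is why this longer sequence is the fallback and not the main route.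

Step 4 (lithiation–borylation). Risks are competing allylic deprotonation of 5, slow 1,2-migration from the hindered 1,1-disubstituted alkenyl boronate, and loss of the silyl ether under MgBr2. The fallback makes the C3–C4 bond by a catalytic asymmetric Nozaki–Hiyama–Kishi alkenylation; it sets out from 3 and 4 and comes back at 9. Boronate 3 is iodinated with retention (NaOH, I2, THF, 0 °C) to give triethyl{[(2E)-3-iodobut-2-en-1-yl]oxy}silane F1. Alcohol 4 is oxidised (Dess–Martin periodinane, NaHCO3, CH2Cl2) to 4-methylpent-3-enal F2, used at once. F1 and F2 are coupled (CrCl2 cat., NiCl2 cat., Mn, Cp2ZrCl2, Kishi-type chiral sulfonamide ligand chosen for the 4S alcohol, MeCN, rt) to give 9, which is desilylated with dilute HCl as in step 4 to give 10.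

Step 5 (Mitsunobu). The ambident coumarin can also react at O2 (2-alkoxychromone) or C3, and the 5-methyl group crowds O4. The fallback reverses the roles so that only the 4-O-ether can form; it sets out from 11 and comes back at 12. Coumarin 11 is chlorinated (POCl3, BnEt3NCl, MeCN, reflux) to give 4-chloro-5-methyl-2H-chromen-2-one F3. The primary alkoxide of diol 10 (1.2 equiv 10, 1.0 equiv NaH, THF, 0 °C) then displaces chloride by addition–elimination at C4 to give 12.

**Further compounds**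
F1 | step 4 | triethyl{[(2E)-3-iodobut-2-en-1-yl]oxy}silane | CC[Si](CC)(CC)OC/C=C(\C)I
F2 | step 4 | 4-methylpent-3-enal | CC(C)=CCC=O
F3 | step 5 | 4-chloro-5-methyl-2H-chromen-2-one | Cc1cccc2oc(=O)cc(Cl)c12
F4 | step 6 | 4-{[(2E,4S)-4-[(tert-butyldimethylsilyl)oxy]-3,7-dimethylocta-2,6-dien-1-yl]oxy}-5-methyl-2H-chromen-2-one | Cc1cccc2oc(=O)cc(OC/C=C(\C)[C@@H](O[Si](C)(C)C(C)(C)C)CC=C(C)C)c12
F5 | step 6 | 4-{[(2E,4S)-4-[(tert-butyldimethylsilyl)oxy]-5-[(2R)-3,3-dimethyloxiran-2-yl]-3-methylpent-2-en-1-yl]oxy}-5-methyl-2H-chromen-2-one | Cc1cccc2oc(=O)cc(OC/C=C(\C)[C@@H](O[Si](C)(C)C(C)(C)C)C[C@H]3OC3(C)C)c12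
F6 | step 6 | 4-{[(2E,4S,6R)-4-[(tert-butyldimethylsilyl)oxy]-3,7-dimethyl-6-[(trimethylsilyl)oxy]octa-2,7-dien-1-yl]oxy}-5-methyl-2H-chromen-2-one | Cc1cccc2oc(=O)cc(OC/C=C(\C)[C@@H](O[Si](C)(C)C(C)(C)C)C[C@@H](O[Si](C)(C)C)C(C)=C)c12
F7 | step 6 | 4-{[(2E,4S,6R)-4-[(tert-butyldimethylsilyl)oxy]-6-hydroxy-3,7-dimethylocta-2,7-dien-1-yl]oxy}-5-methyl-2H-chromen-2-one | Cc1cccc2oc(=O)cc(OC/C=C(\C)[C@@H](O[Si](C)(C)C(C)(C)C)C[C@@H](O)C(C)=C)c12
F8 | step 6 | 4-{[(2E,4S,6R)-4-[(tert-butyldimethylsilyl)oxy]-6-(methanesulfonyloxy)-3,7-dimethylocta-2,7-dien-1-yl]oxy}-5-methyl-2H-chromen-2-one | Cc1cccc2oc(=O)cc(OC/C=C(\C)[C@@H](O[Si](C)(C)C(C)(C)C)C[C@@H](OS(C)(=O)=O)C(C)=C)c12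
F9 | step 6 | 4-{[(2E,4S,6S)-4-[(tert-butyldimethylsilyl)oxy]-6-hydroperoxy-3,7-dimethylocta-2,7-dien-1-yl]oxy}-5-methyl-2H-chromen-2-one | Cc1cccc2oc(=O)cc(OC/C=C(\C)[C@@H](O[Si](C)(C)C(C)(C)C)C[C@H](OO)C(C)=C)c12
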